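**Plan**
- Retrosynthesis: the hydroquinone of ring B is taken back to its quinone, and the quinone is cut at C1'–C2' to a 4-alkynyl-4-hydroxycyclobutenone.
- The carbinol–alkyne bond is then cut to methyl semisquarate and a 2-ethynylchromone, and the C2–alkyne bond to a 2-iodochromone and trimethylsilylacetylene.
- Forward: the pyranone (ring C) is closed on the ring A acetophenone, the 3-methoxy group is installed, and C2 is iodinated and alkynylated.
- The acetylide is then added to the four-membered dione, ring B is grown last by thermal ring expansion, and the quinone is reduced.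
- Stereochemistry: the target is achiral; the one carbinol stereocentre on the way is made as a racemate and is erased in the ring expansion.

Key step: step 10

Assumption: compounds 4, 13 and 16 are racemates (one enantiomer is drawn in each SMILES); none of these centres survives to the target.

**Step 1**
Reactants: 1 2'-hydroxy-3',4'-dimethoxyacetophenone
Product: 3 7,8-dimethoxy-4H-chromen-4-one, via enaminone 2 (not isolated)
Conditions: DMF-DMA, toluene, 100 °C; then conc. HCl, CH2Cl2, 40 °C
Reagents that add atoms: N,N-dimethylformamide dimethyl acetal, COC(OC)N(C)C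
Why: Condensation of the methyl ketone with the amide acetal gives the enaminone, and acid then promotes intramolecular oxa-Michael addition of the phenol and loss of dimethylamine, the standard enaminone route to chromones.

**Step 2**
Reactants: 3 7,8-dimethoxy-4H-chromen-4-one
Product: 5 3-hydroxy-7,8-dimethoxy-4H-chromen-4-one, via chromone epoxide 4 (not isolated)
Conditions: DMDO, acetone/CH2Cl2, 0 °C to rt; then p-TsOH·H2O (cat.), rt
Reagents that add atoms: dimethyldioxirane, CC1(C)OO1
Why: Electrophilic epoxidation of the enol-ether-like C2=C3 bond by the dioxirane, then acid-catalysed opening of the epoxide at the acetal carbon C2 and loss of H-3, is the known epoxidation–isomerisation route from chromones to 3-hydroxychromones; the cis-fused epoxide centres are transient.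

**Step 3**
Reactants: 5 3-hydroxy-7,8-dimethoxy-4H-chromen-4-one
Product: 6 3,7,8-trimethoxy-4H-chromen-4-one
Conditions: MeI, K2CO3, acetone, 56 °C
Reagents that add atoms: iodomethane, CI
Why: Williamson O-methylation of the acidic enolic 3-hydroxyl, as routinely done on flavonols.

**Step 4**
Reactants: 6 3,7,8-trimethoxy-4H-chromen-4-one
Product: 8 2-iodo-3,7,8-trimethoxy-4H-chromen-4-one, via 2-zincated chromone 7 (not isolated)
Conditions: TMPZnCl·LiCl, THF, 25 °C; then I2, 0 °C
Reagents that add atoms: iodine, II
Why: Deprotonative zincation with the hindered zinc amide removes the most acidic proton, H-2, which is flanked by the ring oxygen and the 3-methoxy group, without attacking the pyranone, and iodinolysis of the C–Zn bond gives the 2-iodide (directed metalation–halogenation).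

**Step 5**
Reactants: 8 2-iodo-3,7,8-trimethoxy-4H-chromen-4-one; 9 trimethylsilylacetylene
Product: 10 3,7,8-trimethoxy-2-[(trimethylsilyl)ethynyl]-4H-chromen-4-one
Conditions: PdCl2(PPh3)2 (cat.), CuI (cat.), Et3N, THF, rt
Reagents that add atoms: none
Why: Sonogashira coupling; the 2-iodochromone is a vinylogous acyl iodide that undergoes oxidative addition readily, and a tertiary amine base avoids addition–elimination at C2.

**Step 6**
Reactants: 10 3,7,8-trimethoxy-2-[(trimethylsilyl)ethynyl]-4H-chromen-4-one
Product: 11 2-ethynyl-3,7,8-trimethoxy-4H-chromen-4-one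
Conditions: TBAF, AcOH, THF, 0 °C
Reagents that add atoms: none
Why: Fluoride-induced protodesilylation of the alkynylsilane, buffered with acetic acid so that no basic nucleophile adds to the conjugated enynone.

**Step 7**
Reactants: 12 dimethyl squarate
Product: 13 rac-4-hydroxy-2,3-dimethoxycyclobut-2-en-1-one
Conditions: LiAlH(OtBu)3, THF, −78 to −20 °C; aq. work-up
Reagents that add atoms: none
Why: The mild, bulky alkoxyaluminium hydride adds once, 1,2, to a squarate carbonyl, and the alkoxide formed protects the ring from a second reduction; the new carbinol centre is racemic and is lost in step 8.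

**Step 8**
Reactants: 13 rac-4-hydroxy-2,3-dimethoxycyclobut-2-en-1-one
Product: 14 3-methoxycyclobut-3-ene-1,2-dione
Conditions: conc. HCl (cat.), CH2Cl2, rt
Reagents that add atoms: water, O (the new carbonyl oxygen comes from water after ionisation of the carbinol)
Why: Acid-catalysed ionisation of the carbinol gives an oxygen-stabilised cyclobutenyl cation, which is captured by water at the distal methoxy-bearing carbon and loses methanol, the usual transposition of squarate 1,2-adducts to cyclobutenediones.

**Step 9**
Reactants: 11 2-ethynyl-3,7,8-trimethoxy-4H-chromen-4-one; 14 3-methoxycyclobut-3-ene-1,2-dione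
Product: 16 rac-4-hydroxy-3-methoxy-4-[(3,7,8-trimethoxy-4-oxo-4H-chromen-2-yl)ethynyl]cyclobut-2-en-1-one, via lithium acetylide 15 (not isolated)
Conditions: 11, LiN(SiMe3)2, THF, −78 °C; then cannulate into 14, THF, −78 °C; aq. NH4Cl
Reagents that add atoms: none
Why: 1,2-Addition of a lithium acetylide to a cyclobutenedione should occur at the ketone-like carbonyl next to the methoxy-bearing carbon, since the other carbonyl is a deactivated vinylogous ester; the carbinol centre forms as a racemate and is destroyed in step 10.

**Step 10**
Reactants: 16 rac-4-hydroxy-3-methoxy-4-[(3,7,8-trimethoxy-4-oxo-4H-chromen-2-yl)ethynyl]cyclobut-2-en-1-one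
Product: 19 2-methoxy-5-(3,7,8-trimethoxy-4-oxo-4H-chromen-2-yl)cyclohexa-2,5-diene-1,4-dione, via enynyl ketene 17 (not isolated), via aryl–phenoxyl diradical 18 (not isolated)
Conditions: p-xylene (degassed, ca. 0.01 M), 138 °C
Reagents that add atoms: none
Why: Heating should trigger conrotatory four-electron electrocyclic opening of the C1–C4 bond of the cyclobutenone, with the donor hydroxyl rotating outward so that the alkynyl group lies cis to the ketene arm in 17. The ketene carbon then bonds to the distal, chromone-bearing alkyne carbon in a six-membered (C2–C7-type, formally 6-endo-dig) closure that forms the C1'–C2' bond and ring B as diradical 18, and transfer of the hydroxyl hydrogen to the ring carbon radical gives quinone 19. The closest known reaction type is the Moore cyclization of 4-alkynyl-4-hydroxycyclobutenones to 1,4-benzoquinones. No stereocentre is formed and the racemic carbinol centre of 16 is erased. The substituent pattern is fixed by the substrate, because the methoxy group sits on the ring carbon β to the ketone and must end up para to the chromone-bearing carbon. What the substrate does not guarantee is six- over five-membered closure, which the conjugating chromone favours and which would give an alkylidenecyclopentenedione, so the reaction is run dilute at the lowest temperature that opens the ring and is treated below as the main risk.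

**Step 11**
Reactants: 19 2-methoxy-5-(3,7,8-trimethoxy-4-oxo-4H-chromen-2-yl)cyclohexa-2,5-diene-1,4-dione
Product: 20 diplotrin A, 2-(2,5-dihydroxy-4-methoxyphenyl)-3,7,8-trimethoxy-4H-chromen-4-one
Conditions: Na2S2O4, EtOAc/H2O, rt, under N2
Reagents that add atoms: none
Why: Dithionite reduces the quinone by two electrons to the hydroquinone under biphasic conditions that leave the chromone and the methyl ethers untouched, so no protecting group is needed.

**Compound list**
1 | 2'-hydroxy-3',4'-dimethoxyacetophenone | CC(=O)c1ccc(OC)c(OC)c1O | starting material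
2 | (E)-3-(dimethylamino)-1-(2-hydroxy-3,4-dimethoxyphenyl)prop-2-en-1-one | CN(C)/C=C/C(=O)c1ccc(OC)c(OC)c1O | intermediate
3 | 7,8-dimethoxy-4H-chromen-4-one | COc1ccc2c(=O)ccoc2c1OC | intermediate
4 | rac-2,3-epoxy-7,8-dimethoxychroman-4-one (cis-fused epoxide) | COc1ccc2C(=O)[C@H]3O[C@H]3Oc2c1OC | intermediate
5 | 3-hydroxy-7,8-dimethoxy-4H-chromen-4-one | COc1ccc2c(=O)c(O)coc2c1OC | intermediate
6 | 3,7,8-trimethoxy-4H-chromen-4-one | COc1coc2c(OC)c(OC)ccc2c1=O | intermediate
7 | chloro(3,7,8-trimethoxy-4-oxo-4H-chromen-2-yl)zinc (LiCl complex) | COc1c([Zn]Cl)oc2c(OC)c(OC)ccc2c1=O | intermediate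
8 | 2-iodo-3,7,8-trimethoxy-4H-chromen-4-one | COc1c(I)oc2c(OC)c(OC)ccc2c1=O | intermediate
9 | trimethylsilylacetylene | C#C[Si](C)(C)C | starting material
10 | 3,7,8-trimethoxy-2-[(trimethylsilyl)ethynyl]-4H-chromen-4-one | COc1c(C#C[Si](C)(C)C)oc2c(OC)c(OC)ccc2c1=O | intermediate
11 | 2-ethynyl-3,7,8-trimethoxy-4H-chromen-4-one | COc1c(C#C)oc2c(OC)c(OC)ccc2c1=O | intermediate
12 | dimethyl squarate | COC1=C(OC)C(=O)C1=O | starting material
13 | rac-4-hydroxy-2,3-dimethoxycyclobut-2-en-1-one | COC1=C(OC)[C@@H](O)C1=O | intermediate
14 | 3-methoxycyclobut-3-ene-1,2-dione | COC1=CC(=O)C1=O | intermediate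
15 | lithium acetylide of 11 | COc1c(C#C[Li])oc2c(OC)c(OC)ccc2c1=O | intermediate
16 | rac-4-hydroxy-3-methoxy-4-[(3,7,8-trimethoxy-4-oxo-4H-chromen-2-yl)ethynyl]cyclobut-2-en-1-one | COC1=CC(=O)[C@@]1(O)C#Cc1oc2c(OC)c(OC)ccc2c(=O)c1OC | intermediate
17 | (Z)-enynyl ketene from ring opening of 16 (hydroxyl outward, alkyne cis to the ketene arm) | O=C=C/C(OC)=C(O)\C#Cc1oc2c(OC)c(OC)ccc2c(=O)c1OC | intermediate
18 | six-membered aryl σ-radical/phenoxyl diradical | COc1cc([O])c(-c2oc3c(OC)c(OC)ccc3c(=O)c2OC)[c]c1O | intermediate
19 | 2-methoxy-5-(3,7,8-trimethoxy-4-oxo-4H-chromen-2-yl)cyclohexa-2,5-diene-1,4-dione | COC1=CC(=O)C(c2oc3c(OC)c(OC)ccc3c(=O)c2OC)=CC1=O | intermediate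
20 | diplotrin A | COc1cc(O)c(-c2oc3c(OC)c(OC)ccc3c(=O)c2OC)cc1O | target

**Step count**
Total: 11 steps. Longest linear sequence: 9 steps (steps 1–6, 9, 10, 11); the squarate branch (steps 7, 8) joins at step 9.

**Steps most likely to fail**

1. Step 10. The enynyl ketene may close through the five-membered mode, because the chromone stabilises the exocyclic vinyl radical by conjugation, and material would then be diverted to the ring-contracted dione. Fallback: setting out from 8, Suzuki–Miyaura coupling with commercial 2,4,5-trimethoxyphenylboronic acid (Pd(PPh3)4, K2CO3, dioxane/H2O, 80 °C) should give 3,7,8-trimethoxy-2-(2,4,5-trimethoxyphenyl)-4H-chromen-4-one F1. Oxidative demethylation of its para-dimethoxy pair with (NH4)2Ce(NO3)6 in MeCN/H2O at 0 °C should then give the methoxyquinone, so the route is rejoined at 19.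

2. Step 9. The amide base or the stabilised acetylide may attack the pyranone, or the acetylide may add to the dione in a conjugate sense or at the vinylogous ester carbonyl, instead of adding 1,2 to the ketone. Fallback: setting out from 14, addition of lithium (trimethylsilyl)acetylide (from 9 and n-BuLi, THF, −78 °C) should give rac-4-hydroxy-3-methoxy-4-[(trimethylsilyl)ethynyl]cyclobut-2-en-1-one F2. Buffered fluoride (TBAF, AcOH, THF, 0 °C) should free rac-4-ethynyl-4-hydroxy-3-methoxycyclobut-2-en-1-one F3. Sonogashira coupling of F3 with 8 (PdCl2(PPh3)2, CuI, Et3N, THF, rt) then joins the chromone without any chromone carbanion, and the route is rejoined at 16.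

3. Step 4. The metalated chromone may condense with unreacted chromone, metalation may stay incomplete, or the vinylogous acyl iodide may lose iodide on handling. Fallback: setting out from 6, O-silylation with TBSOTf gives the 4-silyloxybenzopyrylium ion, and conjugate alkynylation at C2 with 9 (CuI, iPr2NEt, CH2Cl2, −40 °C) should give rac-tert-butyl(dimethyl){[3,7,8-trimethoxy-2-[(trimethylsilyl)ethynyl]-2H-chromen-4-yl]oxy}silane F4. Dehydrogenation of this silyl enol ether with DDQ (hydride abstraction at C2, then loss of the silyl group) restores the chromone, so the route is rejoined at 10 without the iodide.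

**Further compounds**
F1 | step 10 | 3,7,8-trimethoxy-2-(2,4,5-trimethoxyphenyl)-4H-chromen-4-one | COc1cc(OC)c(-c2oc3c(OC)c(OC)ccc3c(=O)c2OC)cc1OC
F2 | step 9 | rac-4-hydroxy-3-methoxy-4-[(trimethylsilyl)ethynyl]cyclobut-2-en-1-one | COC1=CC(=O)[C@@]1(O)C#C[Si](C)(C)C
F3 | step 9 | rac-4-ethynyl-4-hydroxy-3-methoxycyclobut-2-en-1-one | COC1=CC(=O)[C@@]1(O)C#C
F4 | step 4 | rac-tert-butyl(dimethyl){[3,7,8-trimethoxy-2-[(trimethylsilyl)ethynyl]-2H-chromen-4-yl]oxy}silane | COC1=C(O[Si](C)(C)C(C)(C)C)c2ccc(OC)c(OC)c2O[C@@H]1C#C[Si](C)(C)C
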